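Assumption: acetal 2 is made from aldehyde 1 in step 1 and not bought. All benzodioxanes are numbered as the target (O1, C2 aryl, C3, O4, C5, C7; C9 on C3), which is not the numbering of their systematic names. In benzodioxoles 4 and 5 the acetal carbon is called C2, the oxygen para to the ester O4 and the oxygen meta to it O1.

## Analysis of the target

The target is a 2,3-dihydro-1,4-benzodioxine. An aromatic ring A (C4a, C5, C6, C7, C8, C8a) is fused to a dioxane ring B (O1, C2, C3, O4). C2 carries the 3,4,5-trimethoxyphenyl ring C, C3 carries the hydroxymethyl carbon C9, C5 a free phenol and C7 an (E)-propenal chain. Ring A is a gallate-type 1,2,3-trioxygenated ring in which O1 lies meta and O4 para to the C7 side chain, and O4 is flanked by the C5 hydroxyl. There are two stereocentres, C2 and C3, both S. They are adjacent and trans (both substituents equatorial on the half-chair), so the relative configuration is the thermodynamic one as long as C3 carries an acidifying group. The absolute configuration has no nearby handle and is the harder half of the stereochemical problem. Sensitive groups are the enal (conjugate addition, reduction; it excludes hydrogenolysis once present), the free phenol, and the C2–O1 bond, a benzylic aryl ether that can ionise under strong acid. The main constitutional difficulty is regiochemical: the aryl-bearing carbon must sit on O1, the CH2OH-bearing carbon on O4, and the three oxygens of ring A must be told apart. The strategy rests on the O1–C2(aryl)–C3–O4 array. Taking C3 out of ring B leaves C2 bonded to both O1 and O4, which is the cyclic acetal of aldehyde 1 with the catechol unit of ring A. Ring B can therefore be made by pushing a carboxyl-bearing carbon into the C2–O4 bond of that benzodioxole.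

## Retrosynthetic reasoning

**14 to 13.** The last bond cut is the O–benzyl bond at C5, which leads back to benzyl ether 13. The phenol stays masked because a free hydroxyl next to O4 would compete for the Lewis acid and as a nucleophile in the ring expansion, whereas an ether oxygen there is wanted as a chelating donor. The enal rules out hydrogenolysis, so the forward step must be a Lewis-acid debenzylation that spares the methyl ethers, the enal and the C2–O1 bond.

**13 to 12.** The Cα=Cβ bond of the propenal is cut, giving aldehyde 12. A stabilised two-carbon ylide should set the E geometry, and the most fragile group enters as late as possible.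

**12 to 11 to 10.** The C7 formyl and the C9 hydroxymethyl are both traced to esters. 12 comes from diol 11 by oxidation of the benzylic alcohol only, and 11 from diester 10 by exhaustive hydride reduction. This puts both carbons at the carboxyl level, which the key step needs: at C3 because only an acceptor-substituted diazo carbon is a usable nucleophile, and at C7 because the ester makes O4 and O1 electronically different.

**10 to 9.** Diester 10 is the single (2S,3R) isomer of the diastereomer mixture 9. C3 is alpha to an ester and to an aryloxy group, so base can equilibrate it to trans. The menthyl ester turns the two ring enantiomers into diastereomers that can be separated. This accepts that the ring-forming step need not be stereoselective.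

**9 to 5 and 8.** The key disconnection cuts C2–C3 and C3–O4, removing C3 with its carboxyl group as a carbene equivalent. What remains are the benzodioxole 5 and the diazo ester 8. Both ring bonds to C3 are made at once, the aryl carbon and both ring oxygens are already joined in a trivially made acetal, and the whole regiochemical problem of ring B shrinks to which acetal C–O bond ionises. The forward reaction has to ionise C2–O4, add the diazo carbon to C2 and return the aryloxide to C3 with loss of the diazo nitrogen.

**5 to 4 to 2 and 3; 2 to 1.** The benzyl group is removed to give phenol 4, and the two acetal C–O bonds are cut to give methyl gallate 3 and dimethyl acetal 2, which comes from aldehyde 1. The two adjacent hydroxyl pairs of 3 are equivalent, so only one benzodioxole can form. The single hydroxyl left over is the future C5 oxygen. The three oxygens of ring A are thus differentiated without any selective protection.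

**8 to 7 to 6.** The diazo ester is traced through bromoacetate 7 to menthol 6, the source of the resolving auxiliary.

## Alternatives that were turned down

**Alternative 1:** oxetane by photocycloaddition, then ring expansion.
- Disconnection: the O1–C2 bond of ring B is traced to an oxetane (O, C2, C3, C9), and the oxetane to a [2+2] photocycloaddition that makes C2–C3 and O–C9.
- Forward key step: irradiation near 350 nm of aldehyde 1 with the aryl vinyl ether A1 (Paternò–Büchi) would give the trans oxetane A2. After loss of a silyl group, a flanking phenol would open the strained ring at benzylic C2 with inversion, closing ring B and freeing the C9 hydroxyl.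
- For it: the regiochemistry of ring B is fixed by construction, because the ether oxygen para to the ester becomes O4 and the two flanking phenols are equivalent. On this point it is stronger than the chosen route, which depends on selective ionisation of one acetal bond. C9 also arrives directly as CH2OH, and a trans oxetane maps stereospecifically onto a trans dioxane.
- Against it: the oxetane forms through a 1,4-biradical, so the cis/trans ratio is not controlled and cannot be corrected later, since C3 then has no acidifying group. A2 is racemic and carries nothing to resolve it by. An aryl vinyl ether is a weaker partner for a triplet aldehyde than an alkyl enol ether, and the electron-rich aldehyde is a poor triplet partner. A1 needs selective 3,5-disilylation of a gallate and vinylation of a doubly flanked phenol.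
- Comparison: the step count is not lower, because the ester-to-enal endgame is the same. In place of built-in regiochemistry, the chosen strategy offers an epimerisable C3 for thermodynamic trans control, a covalently bound resolving group, and a thermal convergent step between partners made in two and three steps.

**Alternative 2:** dehydrogenative closure at benzylic C2.
- Disconnection: O1–C2 is cut at the oxidation level of a benzylic C–H. The precursor is the 4-O-alkyl ether A3, whose C3 stereocentre would be bought from the chiral pool as an epoxide-derived secondary carbinol.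
- Forward key step: DDQ would abstract hydride from the benzylic CH2 of A3 and one of the two equivalent flanking phenols would capture the cation, giving A4.
- For it: the absolute configuration is purchased, so no material is lost in a resolution. Here it is clearly stronger than the chosen route. The regiochemistry is again fixed by symmetry, the C5 phenol needs no protecting group, and C7 is already an aldehyde.
- Against it: ring C is a weak donor for hydride abstraction, because two methoxy groups are meta to the benzylic carbon and the para one is twisted out of conjugation. DDQ may therefore attack the free resorcinol-type phenols first. The product keeps a C2–H that is now benzylic and alpha to oxygen, so it is more easily oxidised than the starting material. The cation can lose a proton towards C3 to give an enol ether. Trans would have to come from kinetic 1,2-induction, with nothing at C3 to equilibrate. The Mitsunobu etherification that makes A3 joins a secondary carbinol to a doubly ortho-substituted phenol.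
- Comparison: the length is similar to the chosen route. The chosen strategy gives up reagent-free absolute control but keeps every oxidation away from free phenols and gets trans under thermodynamic control.

**Alternative 3:** palladium π-allyl closure.
- Disconnection: O4–C3 is cut, with C9 carried as a vinyl group. The O1–C2 bond would first be made by an iridium-catalysed branched-selective allylic etherification that sets C2, and a cross-metathesis would then give the allylic carbonate A5.
- Forward key step: Pd2(dba)3 with a chiral DACH-phenyl bisphosphine (zerovalent palladium) would ionise the carbonate of A5. The para phenol would attack the inner allyl carbon in a 6-exo closure to give the vinyl benzodioxane A6, whose vinyl group is later cleaved to C9.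
- For it: both stereocentres are set by catalysts, and the palladium closure to 2-vinyl benzodioxanes is a well-established reaction type. In enantiocontrol and in precedent for the key step it is stronger than the chosen route.
- Against it: the sequence is long. It needs differentiation of the gallate hydroxyls, etherification, unmasking of a catechol next to a benzylic and allylic aryl ether, metathesis in the presence of that catechol, cyclisation, ozonolysis beside an electron-rich arene, reduction, and then the ester-to-enal endgame. The C2–O1 bond of A5 is both benzylic and allylic, so it can ionise under either metal and erode C2. Ligand and substrate control at C3 may be mismatched.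
- Comparison: the chosen strategy offers a much shorter assembly, with the key-step precursors three and two steps from purchased materials, and puts all of its risk in one step instead of spreading it over several catalytic ones.

Key step: step 6

## Route

Step 1
Reactants: 1 3,4,5-trimethoxybenzaldehyde
Product: 2 5-(dimethoxymethyl)-1,2,3-trimethoxybenzene (dimethyl acetal of 1)
Conditions: HC(OMe)3, TsOH·H2O (cat.), MeOH, rt; Et3N quench
Reagents that add atoms: trimethyl orthoformate, COC(OC)OC; methanol (solvent, exchanges with it), CO
Why: Acid-catalysed acetalisation, driven to completion because the orthoformate consumes the water formed.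

Step 2
Reactants: 2 5-(dimethoxymethyl)-1,2,3-trimethoxybenzene; 3 methyl gallate (methyl 3,4,5-trihydroxybenzoate)
Product: 4 methyl 7-hydroxy-2-(3,4,5-trimethoxyphenyl)-1,3-benzodioxole-5-carboxylate (racemic at the acetal carbon)
Conditions: TsOH·H2O (cat.), toluene, reflux, MeOH removed (4 Å sieves); Et3N quench
Reagents that add atoms: none
Why: Acid-catalysed transacetalisation of a dimethyl acetal with a catechol unit, pulled forward by removal of methanol. The two adjacent hydroxyl pairs of 3 are equivalent, so a single benzodioxole is expected. The acetal stereocentre is racemic and irrelevant, because it is planarised in step 6.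

Step 3
Reactants: 4 methyl 7-hydroxy-2-(3,4,5-trimethoxyphenyl)-1,3-benzodioxole-5-carboxylate
Product: 5 methyl 7-(benzyloxy)-2-(3,4,5-trimethoxyphenyl)-1,3-benzodioxole-5-carboxylate (racemic)
Conditions: BnBr, K2CO3, DMF, rt
Reagents that add atoms: benzyl bromide, BrCc1ccccc1
Why: Williamson etherification of the only free phenol. The acetal and the methyl ester are stable to carbonate base.

Step 4
Reactants: 6 menthol, of the enantiomeric series that gives (2S,3R)-10 on crystallisation in step 7
Product: 7 menthyl bromoacetate
Conditions: BrCH2COBr, NaHCO3, MeCN, 0 °C
Reagents that add atoms: bromoacetyl bromide, BrCC(Br)=O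
Why: Acylation of a secondary alcohol by an acid bromide; the carbinol stereocentre is not touched.

Step 5
Reactants: 7 menthyl bromoacetate
Product: 8 menthyl diazoacetate
Conditions: TsNHNHTs, DBU, THF, 0 °C
Reagents that add atoms: N,N'-ditosylhydrazine, Cc1ccc(cc1)S(=O)(=O)NNS(=O)(=O)c1ccc(C)cc1
Why: N-Alkylation of the ditosylhydrazine by the bromoacetate followed by two base-induced eliminations of sulfinate, the established conversion of bromoacetates into diazoacetates.

Step 6
Reactants: 5 methyl 7-(benzyloxy)-2-(3,4,5-trimethoxyphenyl)-1,3-benzodioxole-5-carboxylate; 8 menthyl diazoacetate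
Product: 9 3-menthyl 7-methyl 5-(benzyloxy)-2-(3,4,5-trimethoxyphenyl)-2,3-dihydro-1,4-benzodioxine-3,7-dicarboxylate, as the mixture of C2/C3 diastereomers (cis and trans, both configurations at C2) that contains the wanted (2S,3R) isomer 10
Conditions: 5, SnCl4 (1.2 equiv), CH2Cl2, −78 °C; then 8 (1.5 equiv) added slowly, −78 to −40 °C; aq. NaHCO3
Reagents that add atoms: none
Why: Proposed new method: SnCl4 should bind the benzyloxy oxygen and the neighbouring acetal oxygen O4 as a five-membered chelate and ionise the C2–O4 bond, giving a tin aryloxide and an oxocarbenium ion at C2 that is stabilised by ring C and by O1. The nucleophilic diazo carbon of 8 then adds to C2 (C2–C3 bond) to give a β-aryloxy α-diazonium ester, and the tethered aryloxide O4 displaces N2 at C3 (O4–C3 bond), so that C3 ends up inserted into the former C2–O4 bond. The closest known reaction types are the Lewis-acid-promoted formal insertion of diazo esters into C–O bonds of acetals and orthoesters and the Rh2(OAc)4-mediated oxonium ylide [1,2]-shift that expands 2-aryl-1,3-dioxolanes to 1,4-dioxanes; neither has been shown on a benzodioxole with an internal aryloxide as the returning nucleophile. Ring B is closed in the 6-exo-tet mode, with N2 leaving outside the new ring. C2 is set by the face of the planar oxocarbenium ion that the diazo ester attacks, which only the remote menthyl group can bias, so both configurations are expected; C3 is set by inversion in the N2 displacement and therefore follows the topicity of the C–C bond formation, so 9 is carried on as a mixture and the single trans isomer is secured in step 7. The selectivity the step needs is ionisation of C2–O4 and not C2–O1: O4 is para to the ester and so the better aryloxide leaving group, O1 is meta to it and so the better donor to the cation it retains, and only O4 can chelate tin together with the benzyloxy oxygen. The step also needs ring closure to outrun the 1,2-hydride or 1,2-aryl shift usual for such diazonium ions; the aryloxide is held in the ion pair three atoms from C3, the acetal is ionised before 8 is added, and the temperature is kept low.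

Step 7
Reactants: 9 diastereomer mixture of the menthyl methyl diester
Product: 10 3-menthyl 7-methyl (2S,3R)-5-(benzyloxy)-2-(3,4,5-trimethoxyphenyl)-2,3-dihydro-1,4-benzodioxine-3,7-dicarboxylate (trans)
Conditions: DBU (0.2 equiv), toluene, rt; then fractional crystallisation (MeOH or hexane–EtOAc), after silica chromatography if needed
Reagents that add atoms: none
Why: Base-mediated epimerisation of the α-aryloxy ester at C3 should move each C2 series to its diequatorial trans isomer, leaving two trans diastereomers that differ in ring configuration relative to the menthyl group. The (2S,3R) isomer is separated from the other by crystallisation; the trans isomer of opposite ring configuration stays in the mother liquor.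

Step 8
Reactants: 10 3-menthyl 7-methyl (2S,3R)-diester
Product: 11 [(2S,3S)-5-(benzyloxy)-2-(3,4,5-trimethoxyphenyl)-2,3-dihydro-1,4-benzodioxine-3,7-diyl]dimethanol (trans)
Conditions: LiAlH4, THF, 0 °C; aq. NaOH work-up
Reagents that add atoms: none
Why: Hydride reduction of both esters to primary alcohols; benzyl and methyl ethers are inert. The geometry at C3 is unchanged, and the descriptor changes from R to S only because CH2OH ranks below C2 whereas the ester ranked above it.

Step 9
Reactants: 11 (2S,3S)-diol
Product: 12 (2S,3S)-5-(benzyloxy)-3-(hydroxymethyl)-2-(3,4,5-trimethoxyphenyl)-2,3-dihydro-1,4-benzodioxine-7-carbaldehyde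
Conditions: activated MnO2, CH2Cl2, rt
Reagents that add atoms: none
Why: MnO2 oxidises benzylic alcohols and leaves saturated primary alcohols, so only the C7 carbinol should be converted.

Step 10
Reactants: 12 (2S,3S)-hydroxy aldehyde
Product: 13 (2E)-3-[(2S,3S)-5-(benzyloxy)-3-(hydroxymethyl)-2-(3,4,5-trimethoxyphenyl)-2,3-dihydro-1,4-benzodioxin-7-yl]prop-2-enal
Conditions: Ph3P=CHCHO (1.2 equiv), toluene, 80 °C
Reagents that add atoms: (triphenylphosphoranylidene)acetaldehyde, O=CC=P(c1ccccc1)(c1ccccc1)c1ccccc1
Why: Wittig olefination with a stabilised ylide, which should give the E enal. The free alcohol is tolerated, and the product enal is less electrophilic than the aryl aldehyde, which limits a second homologation.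

Step 11
Reactants: 13 benzyl-protected enal
Product: 14 (2E)-3-[(2S,3S)-5-hydroxy-3-(hydroxymethyl)-2-(3,4,5-trimethoxyphenyl)-2,3-dihydro-1,4-benzodioxin-7-yl]prop-2-enal (target)
Conditions: BCl3, pentamethylbenzene, CH2Cl2, −78 °C; MeOH then aq. NaHCO3
Reagents that add atoms: none
Why: Lewis-acid cleavage of an aryl benzyl ether with an arene scavenger for the benzyl cation. The short reaction at low temperature should spare the aryl methyl ethers and the enal, and it avoids hydrogenation of the alkene.

## Compound list

1 | 3,4,5-trimethoxybenzaldehyde | COc1cc(C=O)cc(OC)c1OC | starting material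
2 | 5-(dimethoxymethyl)-1,2,3-trimethoxybenzene | COC(OC)c1cc(OC)c(OC)c(OC)c1 | intermediate
3 | methyl gallate | COC(=O)c1cc(O)c(O)c(O)c1 | starting material
4 | methyl 7-hydroxy-2-(3,4,5-trimethoxyphenyl)-1,3-benzodioxole-5-carboxylate (racemic) | COc1cc(C2Oc3cc(C(=O)OC)cc(O)c3O2)cc(OC)c1OC | intermediate
5 | methyl 7-(benzyloxy)-2-(3,4,5-trimethoxyphenyl)-1,3-benzodioxole-5-carboxylate (racemic) | COc1cc(C2Oc3cc(C(=O)OC)cc(OCc4ccccc4)c3O2)cc(OC)c1OC | intermediate
6 | menthol (one enantiomer; menthyl stereochemistry not shown here or in its esters) | CC(C)C1CCC(C)CC1O | starting material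
7 | menthyl bromoacetate | BrCC(=O)OC1CC(C)CCC1C(C)C | intermediate
8 | menthyl diazoacetate | [N-]=[N+]=CC(=O)OC1CC(C)CCC1C(C)C | intermediate
9 | 3-menthyl 7-methyl 5-(benzyloxy)-2-(3,4,5-trimethoxyphenyl)-2,3-dihydro-1,4-benzodioxine-3,7-dicarboxylate, mixture of C2/C3 diastereomers | COc1cc(C2Oc3cc(C(=O)OC)cc(OCc4ccccc4)c3OC2C(=O)OC5CC(C)CCC5C(C)C)cc(OC)c1OC | intermediate
10 | 3-menthyl 7-methyl (2S,3R)-5-(benzyloxy)-2-(3,4,5-trimethoxyphenyl)-2,3-dihydro-1,4-benzodioxine-3,7-dicarboxylate (trans) | COc1cc([C@@H]2Oc3cc(C(=O)OC)cc(OCc4ccccc4)c3O[C@H]2C(=O)OC5CC(C)CCC5C(C)C)cc(OC)c1OC | intermediate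
11 | [(2S,3S)-5-(benzyloxy)-2-(3,4,5-trimethoxyphenyl)-2,3-dihydro-1,4-benzodioxine-3,7-diyl]dimethanol | COc1cc([C@@H]2Oc3cc(CO)cc(OCc4ccccc4)c3O[C@H]2CO)cc(OC)c1OC | intermediate
12 | (2S,3S)-5-(benzyloxy)-3-(hydroxymethyl)-2-(3,4,5-trimethoxyphenyl)-2,3-dihydro-1,4-benzodioxine-7-carbaldehyde | COc1cc([C@@H]2Oc3cc(C=O)cc(OCc4ccccc4)c3O[C@H]2CO)cc(OC)c1OC | intermediate
13 | (2E)-3-[(2S,3S)-5-(benzyloxy)-3-(hydroxymethyl)-2-(3,4,5-trimethoxyphenyl)-2,3-dihydro-1,4-benzodioxin-7-yl]prop-2-enal | COc1cc([C@@H]2Oc3cc(/C=C/C=O)cc(OCc4ccccc4)c3O[C@H]2CO)cc(OC)c1OC | intermediate
14 | (2E)-3-[(2S,3S)-5-hydroxy-3-(hydroxymethyl)-2-(3,4,5-trimethoxyphenyl)-2,3-dihydro-1,4-benzodioxin-7-yl]prop-2-enal | COc1cc([C@@H]2Oc3cc(/C=C/C=O)cc(O)c3O[C@H]2CO)cc(OC)c1OC | target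

## Step count and least certain steps

Total: 11 steps. Longest linear sequence: 9 steps (1, 2, 3, 6, 7, 8, 9, 10, 11, from aldehyde 1). Steps 4 and 5 form the two-step branch to 8.

**Step 6 (key step, proposed new method).** Three things may go wrong.
- Ionisation of C2–O1 instead of C2–O4 would deliver C3 to the wrong oxygen.
- Hydride or aryl migration to the diazonium carbon could outrun the aryloxide and lead to ring-opened enol ethers.
- The Lewis acid could decompose the diazo ester before it meets the cation.

Fallback by known chemistry, from 5 back to 9:
- The acetal of 5 is hydrolysed (aqueous HCl, THF) to methyl 3-(benzyloxy)-4,5-dihydroxybenzoate F1. The acetal has then served as the protecting group that singled out one hydroxyl for benzylation.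
- Separately, purchased ethyl 3-oxo-3-(3,4,5-trimethoxyphenyl)propanoate F2 is transesterified with menthol 6 (toluene, reflux, cat. DMAP) to menthyl 3-oxo-3-(3,4,5-trimethoxyphenyl)propanoate F3. NBS then gives the α-bromo β-keto ester F4.
- Alkylation of F1 with F4 (K2CO3, acetone) at the more acidic para hydroxyl makes the O4–C3 bond and gives the α-aryloxy β-keto ester F5.
- NaBH4 reduces the ketone to the benzylic alcohol F6.
- Mitsunobu closure (PPh3, DIAD, THF) of the remaining phenol onto the benzylic carbon makes O1–C2 and gives the cis/trans mixture 9, where the route is rejoined before step 7.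

**Step 7.** The menthyl group is five bonds from the ring stereocentres, so the two trans diastereomers may co-crystallise or separate poorly. Base-induced opening at C2–O1 (elimination from the C3 enolate) may also cost material if the open form does not reclose. Fallback: from 9, after the DBU treatment, LiAlH4 in THF removes the auxiliary and gives the racemic trans diol F7. This is resolved by preparative chromatography on a polysaccharide-carbamate chiral stationary phase. Its (2S,3S) enantiomer is 11, where the route is rejoined.

**Step 11.** The Lewis acid may not discriminate between the O-benzyl bond and other sites. Possible side processes are ionisation of the benzylic C2–O1 bond (ring opening or loss of configuration at C2), demethylation of the crowded central methoxy group, and addition to the activated enal. Fallback: from 10, the benzyl group is removed while only esters are present. H2 over palladium on carbon (Pd/C) in EtOAc gives the phenol diester F8; the cyclic C2–O1 bond is expected to be cleaved much more slowly than a primary O-benzyl group. LiAlH4 then gives the triol F9. MnO2 oxidises only the benzylic alcohol to the phenolic aldehyde F10. The Wittig reaction of step 10 with (triphenylphosphoranylidene)acetaldehyde gives 14 directly.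

**Step 10.** The product enal may react a second time with the ylide (over-homologation to the dienal), or the stabilised ylide may react sluggishly with the electron-rich aldehyde. Fallback: from 12, a Horner–Wadsworth–Emmons reaction with triethyl phosphonoacetate (LiCl, DBU, MeCN) gives the (E)-cinnamate ester F11. DIBAL-H (CH2Cl2, −78 °C) gives the allylic alcohol F12. MnO2 oxidises the allylic alcohol in preference to the saturated C9 alcohol and gives 13, where the route is rejoined.

## Further compounds

F1 | step 6 | methyl 3-(benzyloxy)-4,5-dihydroxybenzoate | COC(=O)c1cc(O)c(O)c(OCc2ccccc2)c1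
F2 | step 6 | ethyl 3-oxo-3-(3,4,5-trimethoxyphenyl)propanoate | CCOC(=O)CC(=O)c1cc(OC)c(OC)c(OC)c1
F3 | step 6 | menthyl 3-oxo-3-(3,4,5-trimethoxyphenyl)propanoate | COc1cc(C(=O)CC(=O)OC2CC(C)CCC2C(C)C)cc(OC)c1OC
F4 | step 6 | menthyl 2-bromo-3-oxo-3-(3,4,5-trimethoxyphenyl)propanoate (mixture at the bromine-bearing carbon) | COc1cc(C(=O)C(Br)C(=O)OC2CC(C)CCC2C(C)C)cc(OC)c1OC
F5 | step 6 | menthyl 2-[2-(benzyloxy)-6-hydroxy-4-(methoxycarbonyl)phenoxy]-3-oxo-3-(3,4,5-trimethoxyphenyl)propanoate (mixture at C2 of the propanoate) | COc1cc(C(=O)C(Oc2c(O)cc(C(=O)OC)cc2OCc2ccccc2)C(=O)OC3CC(C)CCC3C(C)C)cc(OC)c1OC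
F6 | step 6 | menthyl 2-[2-(benzyloxy)-6-hydroxy-4-(methoxycarbonyl)phenoxy]-3-hydroxy-3-(3,4,5-trimethoxyphenyl)propanoate (mixture of diastereomers) | COc1cc(C(O)C(Oc2c(O)cc(C(=O)OC)cc2OCc2ccccc2)C(=O)OC3CC(C)CCC3C(C)C)cc(OC)c1OC
F7 | step 7 | racemic trans-[5-(benzyloxy)-2-(3,4,5-trimethoxyphenyl)-2,3-dihydro-1,4-benzodioxine-3,7-diyl]dimethanol (equimolar (2S,3S) and (2R,3R)) | COc1cc([C@@H]2Oc3cc(CO)cc(OCc4ccccc4)c3O[C@H]2CO)cc(OC)c1OC.COc1cc([C@H]2Oc3cc(CO)cc(OCc4ccccc4)c3O[C@@H]2CO)cc(OC)c1OC
F8 | step 11 | 3-menthyl 7-methyl (2S,3R)-5-hydroxy-2-(3,4,5-trimethoxyphenyl)-2,3-dihydro-1,4-benzodioxine-3,7-dicarboxylate | COc1cc([C@@H]2Oc3cc(C(=O)OC)cc(O)c3O[C@H]2C(=O)OC4CC(C)CCC4C(C)C)cc(OC)c1OC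
F9 | step 11 | [(2S,3S)-5-hydroxy-2-(3,4,5-trimethoxyphenyl)-2,3-dihydro-1,4-benzodioxine-3,7-diyl]dimethanol | COc1cc([C@@H]2Oc3cc(CO)cc(O)c3O[C@H]2CO)cc(OC)c1OC
F10 | step 11 | (2S,3S)-5-hydroxy-3-(hydroxymethyl)-2-(3,4,5-trimethoxyphenyl)-2,3-dihydro-1,4-benzodioxine-7-carbaldehyde | COc1cc([C@@H]2Oc3cc(C=O)cc(O)c3O[C@H]2CO)cc(OC)c1OC
F11 | step 10 | ethyl (2E)-3-[(2S,3S)-5-(benzyloxy)-3-(hydroxymethyl)-2-(3,4,5-trimethoxyphenyl)-2,3-dihydro-1,4-benzodioxin-7-yl]prop-2-enoate | COc1cc([C@@H]2Oc3cc(/C=C/C(=O)OCC)cc(OCc4ccccc4)c3O[C@H]2CO)cc(OC)c1OC
F12 | step 10 | (2E)-3-[(2S,3S)-5-(benzyloxy)-3-(hydroxymethyl)-2-(3,4,5-trimethoxyphenyl)-2,3-dihydro-1,4-benzodioxin-7-yl]prop-2-en-1-ol | COc1cc([C@@H]2Oc3cc(/C=C/CO)cc(OCc4ccccc4)c3O[C@H]2CO)cc(OC)c1OC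
A1 | alternative 1 | methyl 3,5-bis(tert-butyldimethylsilyloxy)-4-(vinyloxy)benzoate | COC(=O)c1cc(O[Si](C)(C)C(C)(C)C)c(OC=C)c(O[Si](C)(C)C(C)(C)C)c1
A2 | alternative 1 | methyl 3,5-bis(tert-butyldimethylsilyloxy)-4-{[(2R,3S)-2-(3,4,5-trimethoxyphenyl)oxetan-3-yl]oxy}benzoate (trans) | COc1cc([C@H]2OC[C@@H]2Oc2c(O[Si](C)(C)C(C)(C)C)cc(C(=O)OC)cc2O[Si](C)(C)C(C)(C)C)cc(OC)c1OC
A3 | alternative 2 | 3,5-dihydroxy-4-{[(2R)-1-(tert-butyldimethylsilyloxy)-3-(3,4,5-trimethoxyphenyl)propan-2-yl]oxy}benzaldehyde | COc1cc(C[C@H](CO[Si](C)(C)C(C)(C)C)Oc2c(O)cc(C=O)cc2O)cc(OC)c1OC
A4 | alternative 2 | (2S,3S)-3-(tert-butyldimethylsilyloxymethyl)-5-hydroxy-2-(3,4,5-trimethoxyphenyl)-2,3-dihydro-1,4-benzodioxine-7-carbaldehyde (trans, target numbering) | COc1cc([C@@H]2Oc3cc(C=O)cc(O)c3O[C@H]2CO[Si](C)(C)C(C)(C)C)cc(OC)c1OC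
A5 | alternative 3 | methyl 3,4-dihydroxy-5-{[(1R,2E)-4-(methoxycarbonyloxy)-1-(3,4,5-trimethoxyphenyl)but-2-en-1-yl]oxy}benzoate | COc1cc([C@@H](/C=C/COC(=O)OC)Oc2cc(C(=O)OC)cc(O)c2O)cc(OC)c1OC
A6 | alternative 3 | methyl (2S,3S)-5-hydroxy-2-(3,4,5-trimethoxyphenyl)-3-vinyl-2,3-dihydro-1,4-benzodioxine-7-carboxylate (trans, target numbering) | COc1cc([C@@H]2Oc3cc(C(=O)OC)cc(O)c3O[C@H]2C=C)cc(OC)c1OC
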